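**Retrosynthetic overview**
- The acid comes from its methyl ester, whose C3–H is installed last by ionic hydrogenation of a C3 peroxy-hemiketal (trans to C6).
- Both rings come from one acyclic keto epoxy mesylate in a single operation: the C6–C7 oxirane expands to the oxolane through an epoxonium ion (oxolane ring first), and the C3 ketone perhydrate then closes the 1,2-dioxane at C6 (second ring).
- The acyclic precursor is cut at C4–C5: acetoacetate dianion (C1–C4) plus an epoxy bis-mesylate (C5–C24).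
- C5–C24 is cut at C11–C12: a side-chain Grignard reagent (C12–C24) plus a bis-epoxide (C5–C11) made by cross-metathesis and Sharpless epoxidation from (R)-1,2-epoxy-5-hexene and butenediol.
- The side chain is cut at C17=C18: a Z-selective Wittig reaction of a C12–C17 phosphonium salt with (E)-hepta-2,6-dienal.

Assumption: locants C1–C24 follow the acid chain of the target (C1 = carboxyl carbon; C3 and C6 = dioxane carbons; C7 and C10 = oxolane carbons).

**Step 1**
Reactants: 1 1-bromo-6-chlorohexane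
Product: 2 (6-chlorohexyl)triphenylphosphonium bromide
Conditions: PPh3 (1.0 equiv), MeCN, reflux, 24 h
Reagents that add atoms: triphenylphosphine, c1ccc(cc1)P(c1ccccc1)c1ccccc1
Why: SN2 quaternisation of the phosphine (phosphonium salt formation) occurs at the C–Br bond far faster than at C–Cl, so the chloride survives as the later Grignard handle.

**Step 2**
Reactants: 3 pent-4-enal
Product: 4 (2E)-hepta-2,6-dienal
Conditions: Ph3P=CHCHO (1.05 equiv), toluene, 80 °C
Reagents that add atoms: (triphenylphosphoranylidene)acetaldehyde, O=CC=P(c1ccccc1)(c1ccccc1)c1ccccc1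
Why: Wittig olefination with the stabilised formyl ylide is E-selective and sets the future C19=C20 (E) alkene.

**Step 3**
Reactants: 2 (6-chlorohexyl)triphenylphosphonium bromide; 4 (2E)-hepta-2,6-dienal
Product: 6 (5E,7Z)-13-chlorotrideca-1,5,7-triene, via phosphonium ylide 5 (not isolated)
Conditions: NaN(SiMe3)2 (1.0 equiv), THF, −78 °C; then 4, −78 → 0 °C
Reagents that add atoms: none
Why: Salt-free Wittig olefination of a non-stabilised ylide with an enal is kinetically Z-selective and sets C17=C18 (Z) without touching the E-alkene; the primary chloride is inert at this temperature and minor E,E-diene is removed on AgNO3-silica.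

**Step 4**
Reactants: 7 (2R)-2-(but-3-en-1-yl)oxirane; 8 (2Z)-but-2-ene-1,4-diol
Product: 9 (2E)-5-[(2R)-oxiran-2-yl]pent-2-en-1-ol
Conditions: 8 (3 equiv), second-generation Hoveyda–Grubbs catalyst RuCl2(H2IMes)(=CH-C6H4-2-OiPr) (2 mol %), CH2Cl2, 40 °C
Reagents that add atoms: none
Why: Olefin cross-metathesis of the terminal alkene with the symmetrical cis-diol gives mainly the E-allylic alcohol; the epoxide and its stereocentre (future C10) are untouched.

**Step 5**
Reactants: 9 (2E)-5-[(2R)-oxiran-2-yl]pent-2-en-1-ol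
Product: 10 [(2S,3S)-3-{2-[(2R)-oxiran-2-yl]ethyl}oxiran-2-yl]methanol
Conditions: Ti(OiPr)4 (10 mol %), L-(+)-diethyl tartrate (12 mol %), t-BuOOH (2 equiv), 4 Å molecular sieves, CH2Cl2, −20 °C
Reagents that add atoms: tert-butyl hydroperoxide, CC(C)(C)OO
Why: Sharpless asymmetric epoxidation with the L-(+)-tartrate catalyst sets C6 and C7 as the (2S,3S)-trans-epoxide by reagent control; residual Z-allylic alcohol from step 4 reacts much more slowly and is separated.

**Step 6**
Reactants: 6 (5E,7Z)-13-chlorotrideca-1,5,7-triene; 10 [(2S,3S)-3-{2-[(2R)-oxiran-2-yl]ethyl}oxiran-2-yl]methanol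
Product: 14 {(2S,3S)-3-[(3S,10Z,12E)-3-(methylsulfonyloxy)heptadeca-10,12,16-trien-1-yl]oxiran-2-yl}methyl methanesulfonate, via Grignard reagent 11 (not isolated), via chloromagnesium alkoxide 12 (not isolated), via bis(chloromagnesium) dialkoxide 13 (not isolated)
Conditions: 6, Mg, THF, 60 °C; 10, i-PrMgCl (1.0 equiv), THF, −40 °C; add 11 (1.3 equiv), CuI (10 mol %), −40 → −20 °C; then MsCl (2.5 equiv), Et3N, −40 → 0 °C
Reagents that add atoms: methanesulfonyl chloride, CS(=O)(=O)Cl
Why: Copper-catalysed Grignard opening attacks the CH2 of the terminal epoxide (SN2, C10 geometry retained, now the S carbinol) faster than the internal epoxy alkoxide at −40 °C, and in-situ mesylation of both alkoxides prevents 5-exo attack of the C10 oxygen on the internal epoxide.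

**Step 7**
Reactants: 15 methyl 3-oxobutanoate (methyl acetoacetate); 14 {(2S,3S)-3-[(3S,10Z,12E)-3-(methylsulfonyloxy)heptadeca-10,12,16-trien-1-yl]oxiran-2-yl}methyl methanesulfonate
Product: 18 methyl 5-{(2S,3S)-3-[(3S,10Z,12E)-3-(methylsulfonyloxy)heptadeca-10,12,16-trien-1-yl]oxiran-2-yl}-3-oxopentanoate, via dilithium dianion 16 (not isolated), via lithium enolate 17 (not isolated)
Conditions: 15 (2 equiv), LiN(iPr)2 (4.1 equiv), THF, 0 °C; then 14, Bu4NI (0.2 equiv), THF/DMPU, −40 → 0 °C; aq NH4Cl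
Reagents that add atoms: none
Why: Weiler dianion alkylation: the γ-carbon of the acetoacetate dianion displaces the primary epoxymethyl sulfonate (iodide-catalysed SN2) much faster than the hindered secondary C10 mesylate or the internal epoxide, joining C4–C5 with no stereocentre touched.

**Step 8**
Reactants: 18 methyl 5-{(2S,3S)-3-[(3S,10Z,12E)-3-(methylsulfonyloxy)heptadeca-10,12,16-trien-1-yl]oxiran-2-yl}-3-oxopentanoate
Product: 21 methyl 2-[(6R)-3-hydroxy-6-{(2S,5R)-5-[(7Z,9E)-tetradeca-7,9,13-trien-1-yl]oxolan-2-yl}-1,2-dioxan-3-yl]acetate, via ketone perhydrate 19 (not isolated), via epoxonium ion 20 (not isolated)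
Conditions: urea·H2O2 (6 equiv), 2,6-lutidine (1.5 equiv), (CF3)2CHOH, 0 → 25 °C
Reagents that add atoms: hydrogen peroxide (from urea·H2O2), OO
Why: Proposed new method: in the strongly ionising, non-nucleophilic (CF3)2CHOH the epoxide oxygen displaces the C10 mesylate with inversion (5-exo anchimeric assistance), expanding the oxirane to an oxolane through the 1-oxoniabicyclo[3.1.0]hexane (epoxonium) ion 20, whose exocyclic carbon C6 is then opened with inversion by the terminal oxygen of the C3 ketone perhydrate 19 (six-membered transition state, far better placed than attack at C7), so the trans-oxolane (C7 retained, C10 inverted to R) and the erythro C6–C7 junction (C6 inverted to R) arise in one operation; the closest known reaction type is the epoxonium-mediated ring expansion of epoxides triggered by halonium ions or sulfonate solvolysis and terminated by water, alcohols, carboxylates or halides, together with acid-catalysed hydroperoxide opening of epoxides to 1,2-dioxanes, whereas capture of an epoxonium ion by a peroxide nucleophile has not been described.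

**Step 9**
Reactants: 21 methyl 2-[(6R)-3-hydroxy-6-{(2S,5R)-5-[(7Z,9E)-tetradeca-7,9,13-trien-1-yl]oxolan-2-yl}-1,2-dioxan-3-yl]acetate
Product: 23 methyl 2-[(3R,6R)-6-{(2S,5R)-5-[(7Z,9E)-tetradeca-7,9,13-trien-1-yl]oxolan-2-yl}-1,2-dioxan-3-yl]acetate, via peroxycarbenium ion 22 (not isolated)
Conditions: Et3SiH (5 equiv), BF3·OEt2 (2 equiv), CH2Cl2, −78 → −40 °C
Reagents that add atoms: none
Why: Ionic hydrogenation (Kishi-type hemiketal reduction) through the peroxycarbenium ion: axial hydride delivery on the half-chair with the C6 substituent pseudoequatorial leaves CH2CO2Me equatorial, giving the 3,6-trans (3R) dioxane, by analogy with 2,6-cis-oxane formation from hemiketals and with Lewis-acid substitutions of 1,2-dioxan-3-ol derivatives.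

**Step 10**
Reactants: 23 methyl 2-[(3R,6R)-6-{(2S,5R)-5-[(7Z,9E)-tetradeca-7,9,13-trien-1-yl]oxolan-2-yl}-1,2-dioxan-3-yl]acetate
Product: 25 2-[(3R,6R)-6-{(2S,5R)-5-[(7Z,9E)-tetradeca-7,9,13-trien-1-yl]oxolan-2-yl}-1,2-dioxan-3-yl]acetic acid, via lithium carboxylate 24 (not isolated)
Conditions: LiOH (3 equiv), THF/H2O 3:1, 0 °C; then 1 M HCl to pH 3
Reagents that add atoms: lithium hydroxide, [Li+].[OH-]
Why: Saponification (acyl-oxygen ester hydrolysis) at 0 °C is faster than α-deprotonation and retro-oxa-Michael opening of the β-peroxy ester, and no stereocentre is affected.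

**Compound list**
1 | 1-bromo-6-chlorohexane | ClCCCCCCBr | starting material
2 | (6-chlorohexyl)triphenylphosphonium bromide | [Br-].ClCCCCCC[P+](c1ccccc1)(c1ccccc1)c1ccccc1 | intermediate
3 | pent-4-enal | C=CCCC=O | starting material
4 | (2E)-hepta-2,6-dienal | C=CCC/C=C/C=O | intermediate
5 | (6-chlorohexylidene)triphenylphosphorane | ClCCCCCC=P(c1ccccc1)(c1ccccc1)c1ccccc1 | intermediate
6 | (5E,7Z)-13-chlorotrideca-1,5,7-triene | C=CCC/C=C/C=C\CCCCCCl | intermediate
7 | (2R)-2-(but-3-en-1-yl)oxirane | C=CCC[C@@H]1CO1 | starting material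
8 | (2Z)-but-2-ene-1,4-diol | OC/C=C\CO | starting material
9 | (2E)-5-[(2R)-oxiran-2-yl]pent-2-en-1-ol | OC/C=C/CC[C@@H]1CO1 | intermediate
10 | [(2S,3S)-3-{2-[(2R)-oxiran-2-yl]ethyl}oxiran-2-yl]methanol | OC[C@@H]1O[C@H]1CC[C@@H]1CO1 | intermediate
11 | [(6Z,8E)-trideca-6,8,12-trien-1-yl]magnesium chloride | C=CCC/C=C/C=C\CCCCC[Mg]Cl | intermediate
12 | chloromagnesium alkoxide of 10 | Cl[Mg]OC[C@@H]1O[C@H]1CC[C@@H]1CO1 | intermediate
13 | bis(chloromagnesium) dialkoxide of (3S,10Z,12E)-1-[(2S,3S)-3-(hydroxymethyl)oxiran-2-yl]heptadeca-10,12,16-trien-3-ol | Cl[Mg]OC[C@@H]1O[C@H]1CC[C@@H](O[Mg]Cl)CCCCCC/C=C\C=C\CCC=C | intermediate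
14 | {(2S,3S)-3-[(3S,10Z,12E)-3-(methylsulfonyloxy)heptadeca-10,12,16-trien-1-yl]oxiran-2-yl}methyl methanesulfonate | CS(=O)(=O)OC[C@@H]1O[C@H]1CC[C@@H](OS(C)(=O)=O)CCCCCC/C=C\C=C\CCC=C | intermediate
15 | methyl 3-oxobutanoate | COC(=O)CC(C)=O | starting material
16 | dilithium 1,3-dienolate (dianion) of methyl 3-oxobutanoate | [Li+].[Li+].C=C([O-])C=C([O-])OC | intermediate
17 | lithium enolate of 18 | [Li+].COC(=O)C=C([O-])CC[C@@H]1O[C@H]1CC[C@@H](OS(C)(=O)=O)CCCCCC/C=C\C=C\CCC=C | intermediate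
18 | methyl 5-{(2S,3S)-3-[(3S,10Z,12E)-3-(methylsulfonyloxy)heptadeca-10,12,16-trien-1-yl]oxiran-2-yl}-3-oxopentanoate | COC(=O)CC(=O)CC[C@@H]1O[C@H]1CC[C@@H](OS(C)(=O)=O)CCCCCC/C=C\C=C\CCC=C | intermediate
19 | perhydrate of 18 (methyl 3-hydroperoxy-3-hydroxy analogue, C3 unassigned) | COC(=O)CC(O)(OO)CC[C@@H]1O[C@H]1CC[C@@H](OS(C)(=O)=O)CCCCCC/C=C\C=C\CCC=C | intermediate
20 | epoxonium methanesulfonate: 1-oxoniabicyclo[3.1.0]hexane with O+ bonded to C6, C7 and C10, C6 bearing the perhydrate chain and C10 the trienyl chain | COC(=O)CC(O)(OO)CC[C@@H]1[O+]2[C@H]1CC[C@H]2CCCCCC/C=C\C=C\CCC=C.CS(=O)(=O)[O-] | intermediate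
21 | methyl 2-[(6R)-3-hydroxy-6-{(2S,5R)-5-[(7Z,9E)-tetradeca-7,9,13-trien-1-yl]oxolan-2-yl}-1,2-dioxan-3-yl]acetate (C3 hemiketal, anomer mixture) | C=CCC/C=C/C=C\CCCCCC[C@@H]1CC[C@@H]([C@H]2CCC(O)(CC(=O)OC)OO2)O1 | intermediate
22 | peroxycarbenium ion (C3=O+ of the dioxane ring, hydroxytrifluoroborate counter-ion) | C=CCC/C=C/C=C\CCCCCC[C@@H]1CC[C@@H]([C@H]2CCC(CC(=O)OC)=[O+]O2)O1.O[B-](F)(F)F | intermediate
23 | methyl 2-[(3R,6R)-6-{(2S,5R)-5-[(7Z,9E)-tetradeca-7,9,13-trien-1-yl]oxolan-2-yl}-1,2-dioxan-3-yl]acetate | C=CCC/C=C/C=C\CCCCCC[C@@H]1CC[C@@H]([C@H]2CC[C@H](CC(=O)OC)OO2)O1 | intermediate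
24 | lithium salt of 25 | [Li+].C=CCC/C=C/C=C\CCCCCC[C@@H]1CC[C@@H]([C@H]2CC[C@H](CC(=O)[O-])OO2)O1 | intermediate
25 | 2-[(3R,6R)-6-{(2S,5R)-5-[(7Z,9E)-tetradeca-7,9,13-trien-1-yl]oxolan-2-yl}-1,2-dioxan-3-yl]acetic acid | C=CCC/C=C/C=C\CCCCCC[C@@H]1CC[C@@H]([C@H]2CC[C@H](CC(=O)O)OO2)O1 | target

**Totals**
Total steps: 10. Longest linear sequence: 7 (steps 1, 3, 6, 7, 8, 9, 10; the branch through steps 4 and 5 is equally long).

**Steps most likely to fail**

Step 6. The copper-catalysed opening must choose the terminal over the internal epoxide. The C10 alkoxide must be mesylated before it attacks the internal epoxide (5-exo), and MgCl2 may form chlorohydrins. The fallback sets out from 9 and returns at 14, with the side chain joined before the second epoxide exists. Compound 9 is silylated (TBSCl, imidazole) to tert-butyl(dimethyl){[(2E)-5-[(2R)-oxiran-2-yl]pent-2-en-1-yl]oxy}silane F1. Its only epoxide is opened with 11/CuI and the alkoxide trapped with MsCl to give (2E,6S,13Z,15E)-1-[(tert-butyldimethylsilyl)oxy]icosa-2,13,15,19-tetraen-6-yl methanesulfonate F2. HF·pyridine then frees (2E,6S,13Z,15E)-1-hydroxyicosa-2,13,15,19-tetraen-6-yl methanesulfonate F3. Sharpless epoxidation as in step 5 gives (3S,10Z,12E)-1-[(2S,3S)-3-(hydroxymethyl)oxiran-2-yl]heptadeca-10,12,16-trien-3-yl methanesulfonate F4, and MsCl/Et3N converts it to 14.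

Step 7. The primary epoxymethyl mesylate may be too sluggish, letting attack at the C10 mesylate or O-alkylation of the product enolate by the epoxide compete. The fallback sets out from 10 and returns at 18, reversing the order of the two fragment unions. Tf2O/2,6-lutidine at −78 °C gives [(2S,3S)-3-{2-[(2R)-oxiran-2-yl]ethyl}oxiran-2-yl]methyl trifluoromethanesulfonate F5. Dianion 16 at −78 °C gives methyl 3-oxo-5-[(2S,3S)-3-{2-[(2R)-oxiran-2-yl]ethyl}oxiran-2-yl]pentanoate F6. Its sodium enolate (NaH) is treated with 11/CuI at −40 °C and quenched cold with NH4Cl to give methyl 5-{(2S,3S)-3-[(3S,10Z,12E)-3-hydroxyheptadeca-10,12,16-trien-1-yl]oxiran-2-yl}-3-oxopentanoate F7. Immediate mesylation (MsCl, Et3N, −20 °C) gives 18.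

Step 8 (the new reaction). Possible failures:
- the ketone oxygen or the perhydrate hydroxyl may capture C6 through a five-membered transition state, giving a 2-hydroperoxyoxolane;
- the epoxonium ion may open at C7, giving an oxane;
- H2O2 in (CF3)2CHOH may oxidise the diene.

If the perhydrate opens the hydrogen-bonded epoxide before the mesylate ionises, the C7 hydroxyl then displaces the mesylate and the same 21 results. The fallback uses known chemistry, sets out from 18 and returns at 21. Ethereal H2O2 with catalytic H3PMo12O40 in Et2O at 0 °C effects the established acid-catalysed 6-exo perhydrolysis of the epoxide with hemiketalisation. This gives methyl 2-[(6R)-3-hydroxy-6-[(1S,4S,11Z,13E)-1-hydroxy-4-(methylsulfonyloxy)octadeca-11,13,17-trien-1-yl]-1,2-dioxan-3-yl]acetate F8. Warming F8 with 2,6-lutidine in MeCN at 45 °C closes the oxolane by intramolecular Williamson etherification (C7–OH displaces the C10 mesylate with inversion) to give 21.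

**Further compounds**
F1 | step 6 | tert-butyl(dimethyl){[(2E)-5-[(2R)-oxiran-2-yl]pent-2-en-1-yl]oxy}silane | CC(C)(C)[Si](C)(C)OC/C=C/CC[C@@H]1CO1
F2 | step 6 | (2E,6S,13Z,15E)-1-[(tert-butyldimethylsilyl)oxy]icosa-2,13,15,19-tetraen-6-yl methanesulfonate | CC(C)(C)[Si](C)(C)OC/C=C/CC[C@@H](OS(C)(=O)=O)CCCCCC/C=C\C=C\CCC=C
F3 | step 6 | (2E,6S,13Z,15E)-1-hydroxyicosa-2,13,15,19-tetraen-6-yl methanesulfonate | OC/C=C/CC[C@@H](OS(C)(=O)=O)CCCCCC/C=C\C=C\CCC=C
F4 | step 6 | (3S,10Z,12E)-1-[(2S,3S)-3-(hydroxymethyl)oxiran-2-yl]heptadeca-10,12,16-trien-3-yl methanesulfonate | OC[C@@H]1O[C@H]1CC[C@@H](OS(C)(=O)=O)CCCCCC/C=C\C=C\CCC=C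
F5 | step 7 | [(2S,3S)-3-{2-[(2R)-oxiran-2-yl]ethyl}oxiran-2-yl]methyl trifluoromethanesulfonate | FC(F)(F)S(=O)(=O)OC[C@@H]1O[C@H]1CC[C@@H]1CO1
F6 | step 7 | methyl 3-oxo-5-[(2S,3S)-3-{2-[(2R)-oxiran-2-yl]ethyl}oxiran-2-yl]pentanoate | COC(=O)CC(=O)CC[C@@H]1O[C@H]1CC[C@@H]1CO1
F7 | step 7 | methyl 5-{(2S,3S)-3-[(3S,10Z,12E)-3-hydroxyheptadeca-10,12,16-trien-1-yl]oxiran-2-yl}-3-oxopentanoate | COC(=O)CC(=O)CC[C@@H]1O[C@H]1CC[C@@H](O)CCCCCC/C=C\C=C\CCC=C
F8 | step 8 | methyl 2-[(6R)-3-hydroxy-6-[(1S,4S,11Z,13E)-1-hydroxy-4-(methylsulfonyloxy)octadeca-11,13,17-trien-1-yl]-1,2-dioxan-3-yl]acetate | C=CCC/C=C/C=C\CCCCCC[C@H](OS(C)(=O)=O)CC[C@H](O)[C@H]1CCC(O)(CC(=O)OC)OO1
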